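Both halves of the target are (+)-catechin, and everything rests on one disconnection: the biaryl bond between C6' of the catechol ring B of one flavan and C6 of the phloroglucinol ring A of the other. The key step exploits the 3',4'-dihydroxy pattern of ring B: anodic oxidation converts it into an o-quinone whose C6' is the open β-carbon, and C6 of ring A, flanked by the C5 and C7 oxygens, adds to it; tautomerisation restores the catechol. The precursors are 6,8-dibromocatechin (quinone partner, ring A blocked) and 8-bromo-tetra-O-benzylcatechin (nucleophile, C8 blocked, ring B masked). All bromines and benzyl groups leave in one final hydrogenolysis.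

Key step: step 4

Remark: the target SMILES defines no axial configuration at the tri-ortho-substituted biaryl bond, so its rotamers are treated as not resolved; the four carbon stereocentres (2R,3S in each unit) are taken unchanged from (+)-catechin.

Step 1
Reactants: 1 (+)-catechin, (2R,3S)-2-(3,4-dihydroxyphenyl)chromane-3,5,7-triol
Product: 2 5,7,3',4'-tetra-O-benzyl-(+)-catechin (3-OH free)
Conditions: BnBr (4.2 equiv), K2CO3, DMF, 0 °C to rt, Ar
Reagents that add atoms: benzyl bromide, BrCc1ccccc1
Why: Williamson etherification in which the four phenols, far more acidic than the secondary 3-OH, are alkylated chemoselectively by carbonate base while exclusion of air prevents catechol oxidation; C2 and C3 are not touched.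

Step 2
Reactants: 2 5,7,3',4'-tetra-O-benzyl-(+)-catechin
Product: 3 8-bromo-5,7,3',4'-tetra-O-benzyl-(+)-catechin
Conditions: NBS (1.0 equiv), CH2Cl2, −78 °C to rt
Reagents that add atoms: N-bromosuccinimide, O=C1CCC(=O)N1Br
Why: electrophilic aromatic bromination of the most electron-rich ring (ring A), where C8 (between O7 and the ring oxygen O1) is less hindered than C6 (between two benzyloxy groups), a regiochemistry well established for benzylated flavan-3-ols; no stereocentre is involved.

Step 3
Reactants: 1 (+)-catechin
Product: 4 6,8-dibromo-(+)-catechin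
Conditions: NBS (2.05 equiv), THF–MeCN, −20 to 0 °C, dark
Reagents that add atoms: N-bromosuccinimide, O=C1CCC(=O)N1Br
Why: twofold electrophilic aromatic bromination at C6 and C8 of ring A, each ortho/para to three oxygens and therefore far more reactive than any position of the catechol ring B, so two equivalents should stop at the ring A dibromide; no stereocentre is involved.

Step 4
Reactants: 4 6,8-dibromo-(+)-catechin; 3 8-bromo-5,7,3',4'-tetra-O-benzyl-(+)-catechin
Product: 6 tribromo tetra-O-benzyl dimer, via 6,8-dibromocatechin o-quinone 5 (not isolated)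
Conditions: undivided cell, graphite anode, Pt wire cathode, controlled potential at the first anodic wave of 4 (set by cyclic voltammetry), about 2 F per mole of 4, 3 (1.5 equiv), Bu4NPF6 (0.1 M), HFIP–CH2Cl2 (1:1), 0 °C, Ar
Reagents that add atoms: none
Why: Anodic two-electron, two-proton oxidation of the 3',4'-catechol of ring B of 4 (the only free catechol present, oxidised well below the potential of the benzyl aryl ethers of 3) gives o-quinone 5, in which the C4' carbonyl makes C6' the only unsubstituted β-carbon; C6 of ring A of 3, activated by the C5, C7 and C8a oxygens, adds to C6' in a Friedel–Crafts-type 1,4-addition assisted by hydrogen bonding of HFIP to the quinone, enolisation of the adduct restores the catechol, and the two protons are reduced to H2 at the cathode. The closest known reaction type is the anodic oxidation of catechols to o-quinones with in situ conjugate addition of carbon nucleophiles, and the same quinone–ring A addition is the way the B-type dehydrodicatechins arise when catechin is oxidised. No ring is closed and no stereocentre is formed; the four stereocentres come unchanged from (+)-catechin and the new biaryl axis is not configurationally defined in the target. Role selectivity: 4 cannot act as the carbon nucleophile because C6 and C8 of its ring A carry bromine, and 3 cannot become a quinone because its ring B is benzylated. Site selectivity: bromine at C8 of 3 leaves C6 as the only free position of its ring A, and 1,4-addition of carbon nucleophiles to a 4-substituted o-quinone goes to the carbon para to the C3' oxygen, which is C6'. Limiting the charge to about 2 F per mole of 4 and using 3 in excess should restrain further oxidation of the product catechol, which has no free hydroxyl ortho to the new bond that could cyclise onto a quinone.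

Step 5
Reactants: 6 tribromo tetra-O-benzyl dimer
Product: 7 target
Conditions: H2 (1 atm), Pd(OH)2/C, NaOAc (3.5 equiv), THF–MeOH–H2O, rt; filtration and work-up under Ar
Reagents that add atoms: none
Why: palladium-catalysed hydrogenolysis cleaves the four benzyl aryl ethers and hydrodehalogenates the three aryl bromides in one operation, with acetate buffering the HBr, while the cyclic C2–O1 ethers and the four stereocentres are not affected under these mild conditions.

Compound list
1 | (+)-catechin, (2R,3S)-2-(3,4-dihydroxyphenyl)chromane-3,5,7-triol | Oc1cc(O)c2c(c1)O[C@H](c1ccc(O)c(O)c1)[C@@H](O)C2 | starting material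
2 | 5,7,3',4'-tetra-O-benzyl-(+)-catechin | c1ccccc1COc1cc(OCc3ccccc3)c2c(c1)O[C@H](c1ccc(OCc3ccccc3)c(OCc3ccccc3)c1)[C@@H](O)C2 | intermediate
3 | 8-bromo-5,7,3',4'-tetra-O-benzyl-(+)-catechin | c1ccccc1COc1cc(OCc3ccccc3)c2c(c1Br)O[C@H](c1ccc(OCc3ccccc3)c(OCc3ccccc3)c1)[C@@H](O)C2 | intermediate
4 | 6,8-dibromo-(+)-catechin | Oc1c(Br)c(O)c2c(c1Br)O[C@H](c1ccc(O)c(O)c1)[C@@H](O)C2 | intermediate
5 | 6,8-dibromocatechin o-quinone (ring B as 3',4'-dione, not isolated) | Oc1c(Br)c(O)c2c(c1Br)O[C@H](C1=CC(=O)C(=O)C=C1)[C@@H](O)C2 | intermediate
6 | tribromo tetra-O-benzyl dimer (C6' of ring B of the dibromo unit bonded to C6 of ring A of the benzylated unit) | Oc1c(Br)c(O)c2c(c1Br)O[C@H](c1cc(O)c(O)cc1-c1c(OCc4ccccc4)c(Br)c3c(c1OCc4ccccc4)C[C@H](O)[C@@H](c1ccc(OCc4ccccc4)c(OCc4ccccc4)c1)O3)[C@@H](O)C2 | intermediate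
7 | target, both units (2R,3S) | Oc1cc(O)c2c(c1)O[C@H](c1cc(O)c(O)cc1-c1c(O)cc3c(c1O)C[C@H](O)[C@@H](c1ccc(O)c(O)c1)O3)[C@@H](O)C2 | target

Total step count: 5. Longest linear sequence: 4 steps (1 → 2 → 3 → 6 → 7; steps 1, 2, 4 and 5).

Steps most likely to fail

Step 4. The conjugate addition of the hindered, bromine-deactivated aryl ether may be slower than the side reactions of the quinone. These are tautomerisation to a quinone methide (which would scramble C2), attack by phenolic oxygen, and further oxidation of the product catechol. Fallback (sets out from 2 and 3, comes back at 7): the same bond would be made by Suzuki–Miyaura coupling. NIS with catalytic TFA in CH2Cl2 should iodinate the one free ring A position of 3 to give 8-bromo-6-iodo-5,7,3',4'-tetra-O-benzyl-(+)-catechin F1. NBS (2 equiv) should convert 2 into 6,8-dibromo-5,7,3',4'-tetra-O-benzyl-(+)-catechin F2. With ring A filled, NIS/TFA should iodinate ring B at C6' (para to the 3'-benzyloxy group) to give 6,8-dibromo-6'-iodo-5,7,3',4'-tetra-O-benzyl-(+)-catechin F3. Miyaura borylation at the C–I bond (B2pin2, PdCl2(dppf), KOAc, dioxane, 80 °C) should give 6,8-dibromo-6'-(4,4,5,5-tetramethyl-1,3,2-dioxaborolan-2-yl)-5,7,3',4'-tetra-O-benzyl-(+)-catechin F4. Coupling of F4 with F1 at its C–I bond (Pd(OAc)2, SPhos, K3PO4, toluene–H2O, 90 °C), the doubly flanked, electron-rich C–Br bonds reacting more slowly, should give the octa-O-benzyl tribromo biaryl F5. The conditions of step 5 should convert F5 into 7.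

Step 3. The brominating agent may oxidise the unprotected catechol instead of brominating ring A, and bromination may run on to C6' of ring B. Fallback (sets out from 1, comes back at 4): the catechol would be masked first. Dichlorodiphenylmethane (Ph2CCl2, Ph2O, 170 °C) should give 3',4'-O-diphenylmethylene-(+)-catechin F6. NBS (2 equiv, THF, −20 °C) should then brominate C6 and C8 with no free catechol present, giving 6,8-dibromo-3',4'-O-diphenylmethylene-(+)-catechin F7. Acidic hydrolysis of the ketal (AcOH–H2O, 100 °C) should release 4.

Step 5. Hydrodebromination of the three flanked aryl bromides may stall through poisoning of the catalyst by bromide while the benzyl ethers are still being cleaved, leaving partly deprotected material. Fallback (sets out from 6, comes back at 7): the two deprotections would be separated. BCl3 with pentamethylbenzene as cation scavenger (CH2Cl2, −78 °C, then MeOH) should cleave the four benzyl ethers without touching the aryl bromides, giving the tribromo dimer F8. Hydrodebromination of F8 alone (H2, Pd/C, NaOAc, MeOH, rt) should then give 7.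

Further compounds
F1 | step 4 | 8-bromo-6-iodo-5,7,3',4'-tetra-O-benzyl-(+)-catechin | c1ccccc1COc1c(I)c(OCc3ccccc3)c2c(c1Br)O[C@H](c1ccc(OCc3ccccc3)c(OCc3ccccc3)c1)[C@@H](O)C2
F2 | step 4 | 6,8-dibromo-5,7,3',4'-tetra-O-benzyl-(+)-catechin | c1ccccc1COc1c(Br)c(OCc3ccccc3)c2c(c1Br)O[C@H](c1ccc(OCc3ccccc3)c(OCc3ccccc3)c1)[C@@H](O)C2
F3 | step 4 | 6,8-dibromo-6'-iodo-5,7,3',4'-tetra-O-benzyl-(+)-catechin | c1ccccc1COc1c(Br)c(OCc3ccccc3)c2c(c1Br)O[C@H](c1cc(OCc3ccccc3)c(OCc3ccccc3)cc1I)[C@@H](O)C2
F4 | step 4 | 6,8-dibromo-6'-(4,4,5,5-tetramethyl-1,3,2-dioxaborolan-2-yl)-5,7,3',4'-tetra-O-benzyl-(+)-catechin | c1ccccc1COc1c(Br)c(OCc3ccccc3)c2c(c1Br)O[C@H](c1cc(OCc3ccccc3)c(OCc3ccccc3)cc1B4OC(C)(C)C(C)(C)O4)[C@@H](O)C2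
F5 | step 4 | octa-O-benzyl tribromo biaryl | c1ccccc1COc1c(Br)c(OCc3ccccc3)c2c(c1Br)O[C@H](c1cc(OCc3ccccc3)c(OCc3ccccc3)cc1-c1c(OCc4ccccc4)c(Br)c3c(c1OCc4ccccc4)C[C@H](O)[C@@H](c1ccc(OCc4ccccc4)c(OCc4ccccc4)c1)O3)[C@@H](O)C2
F6 | step 3 | 3',4'-O-diphenylmethylene-(+)-catechin | Oc1cc(O)c2c(c1)O[C@H](c1ccc3OC(c4ccccc4)(c4ccccc4)Oc3c1)[C@@H](O)C2
F7 | step 3 | 6,8-dibromo-3',4'-O-diphenylmethylene-(+)-catechin | Oc1c(Br)c(O)c2c(c1Br)O[C@H](c1ccc3OC(c4ccccc4)(c4ccccc4)Oc3c1)[C@@H](O)C2
F8 | step 5 | tribromo dimer | Oc1c(Br)c(O)c2c(c1Br)O[C@H](c1cc(O)c(O)cc1-c1c(O)c(Br)c3c(c1O)C[C@H](O)[C@@H](c1ccc(O)c(O)c1)O3)[C@@H](O)C2
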